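**Plan**

- Numbering: 1,4-naphthoquinone with C1=O peri to C8–OH, C4=O peri to C5–OMe, side chain on C2, carbinol carbon C1'. The retrosynthesis cuts the C1'–O ester bond first, then the three ring B bonds C3–C4, C1–C2 and C1–C8a.
- Enabling feature: ring B (C1–C4, C4a, C8a) is 1,4-dioxygenated and carries its only carbon substituent on C2, beside the C1 carbonyl that faces C8–OH, while C4 faces C5–OMe. An ortho-methoxyaryl(methoxy)carbene of chromium (C4, C4a, C8a, ring A), one CO (C1) and a terminal alkyne (C3, C2 with the side chain) map onto this pattern.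
- Forward: the alkyne (steps 1–5) and the carbene complex (steps 6–7) are made separately. Step 8 joins them and closes ring B onto the purchased ring A as a 4-methoxy-1-naphthol.
- Oxidation to the quinone, removal of the MOM and TBS groups and esterification of C1'–OH finish the molecule (steps 9–11).
- The single stereocentre (C1', S) is set by Noyori transfer hydrogenation of an alkynyl ketone (step 3) and is only carried along afterwards.

Key step: step 8

Assumption: on exposure to air the tricarbonylchromium fragment of 16 is taken to end as Cr2O3 and carbon monoxide.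

**Route**

Step 1
Reactants: 1 4-methylpent-3-enoic acid
Product: 3 N-methoxy-N,4-dimethylpent-3-enamide, via acyl imidazolide 2 (not isolated)
Conditions: 1,1'-carbonyldiimidazole (1.1 equiv), CH2Cl2, 0 °C → rt; then MeNH(OMe)·HCl (1.2 equiv), rt
Reagents that add atoms: N,O-dimethylhydroxylamine hydrochloride, CNOC.Cl
Why: Amide coupling through the acyl imidazolide needs no added base, so the β,γ-alkene of 1 should not be drawn into conjugation while the N-methoxy-N-methylamide forms.

Step 2
Reactants: 3 N-methoxy-N,4-dimethylpent-3-enamide; 4 ethynyltrimethylsilane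
Product: 6 6-methyl-1-(trimethylsilyl)hept-5-en-1-yn-3-one, via lithium (trimethylsilyl)acetylide 5 (not isolated)
Conditions: 4 (1.3 equiv), n-BuLi (1.25 equiv), THF, −78 °C; then 3, −78 → −20 °C; inverse quench into cold 1 M HCl
Reagents that add atoms: none
Why: Weinreb ketone synthesis, in which the chelated tetrahedral adduct prevents a second addition and the cold acidic inverse quench keeps the released amine protonated so that it neither adds to the ynone nor shifts the skipped alkene.

Step 3
Reactants: 6 6-methyl-1-(trimethylsilyl)hept-5-en-1-yn-3-one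
Product: 7 (S)-6-methyl-1-(trimethylsilyl)hept-5-en-1-yn-3-ol
Conditions: Ru[(S,S)-TsNCHPhCHPhNH](p-cymene) (preformed amido complex, 2 mol %), i-PrOH, rt
Reagents that add atoms: none
Why: Noyori asymmetric transfer hydrogenation of an alkynyl ketone delivers hydride from ruthenium and a proton from the ligand NH through a six-membered outer-sphere transition state, and with the (S,S) ligand the alkynyl group takes the place an aryl group has in aryl ketone reductions, so the S alcohol is expected, while the base-free catalyst should leave the skipped alkene in place.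

Step 4
Reactants: 7 (S)-6-methyl-1-(trimethylsilyl)hept-5-en-1-yn-3-ol
Product: 8 (S)-tert-butyldimethyl{[6-methyl-1-(trimethylsilyl)hept-5-en-1-yn-3-yl]oxy}silane
Conditions: TBSCl (1.2 equiv), imidazole (2.5 equiv), DMF, 0 °C → rt
Reagents that add atoms: tert-butyldimethylsilyl chloride, CC(C)(C)[Si](C)(C)Cl
Why: Silyl ether formation on an unhindered secondary propargylic alcohol is routine, does not touch the stereocentre and avoids isolating the volatile free alkynol.

Step 5
Reactants: 8 (S)-tert-butyldimethyl{[6-methyl-1-(trimethylsilyl)hept-5-en-1-yn-3-yl]oxy}silane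
Product: 9 (S)-tert-butyldimethyl[(6-methylhept-5-en-1-yn-3-yl)oxy]silane
Conditions: K2CO3 (0.2 equiv), MeOH, 0 °C → rt
Reagents that add atoms: none
Why: Protodesilylation by catalytic methoxide is selective because the alkynyl C–SiMe3 bond is far more labile to K2CO3 in MeOH than the tert-butyldimethylsilyl ether.

Step 6
Reactants: 10 3-bromo-4-methoxyphenol
Product: 11 2-bromo-1-methoxy-4-(methoxymethoxy)benzene
Conditions: MOMCl (1.3 equiv), i-Pr2NEt (1.5 equiv), CH2Cl2, 0 °C → rt
Reagents that add atoms: chloromethyl methyl ether, COCCl
Why: O-Alkylation of the phenol with MOMCl and a hindered amine gives an acetal ether that tolerates the organolithium and chromium chemistry that follows and keeps this oxygen distinct from the methyl ether.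

Step 7
Reactants: 11 2-bromo-1-methoxy-4-(methoxymethoxy)benzene; 12 chromium hexacarbonyl, Cr(CO)6
Product: 15 pentacarbonyl{methoxy[2-methoxy-5-(methoxymethoxy)phenyl]methylidene}chromium, via aryllithium 13 (not isolated), via lithium acylchromate 14 (not isolated)
Conditions: n-BuLi (1.05 equiv), Et2O, −78 °C; Cr(CO)6 (1.0 equiv), Et2O, 0 °C → rt; evaporate; Me3OBF4 (1.3 equiv), CH2Cl2, 0 °C → rt
Reagents that add atoms: trimethyloxonium tetrafluoroborate, C[O+](C)C.F[B-](F)(F)F
Why: Fischer carbene synthesis, in which bromine–lithium exchange at −78 °C outruns deprotonation beside the MOM ether, the aryllithium adds to a CO ligand of Cr(CO)6 and the acylchromate oxygen is methylated by the Meerwein salt.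

Step 8
Reactants: 15 pentacarbonyl{methoxy[2-methoxy-5-(methoxymethoxy)phenyl]methylidene}chromium; 9 (S)-tert-butyldimethyl[(6-methylhept-5-en-1-yn-3-yl)oxy]silane
Product: 17 (S)-2-[1-(tert-butyldimethylsilyloxy)-4-methylpent-3-enyl]-4,5-dimethoxy-8-(methoxymethoxy)naphthalen-1-ol, via naphthol tricarbonylchromium complex 16 (not isolated)
Conditions: 15 (1.3 equiv), 9 (1.0 equiv), THF (0.05 M), 50 °C, Ar; then air, Et2O, rt; filtration through silica, used at once
Reagents that add atoms: none
Why: Dötz benzannulation: loss of one CO from 15 (eased by the chelating ortho-methoxy group) lets 9 insert into the Cr=C bond to give a vinylcarbene, CO insertion gives a chromium-bound vinylketene, and 6π electrocyclization onto the free ortho carbon of the aryl ring followed by tautomerization gives complex 16, from which air releases 17. The closest known reaction type is the benzannulation of aryl(methoxy)carbene pentacarbonylchromium complexes with terminal propargylic ethers. Ring B is the only ring formed and closes as a six-membered carbocycle by electrocyclic closure of the dienylketene, which makes the C1–C8a bond after C3–C4 and C1–C2. No stereocentre is created, and the S centre of 9 takes part in no bond change and should be carried over intact. The step needs regioselective alkyne insertion, secured by the steric difference between the alkyne termini (the unsubstituted CH bonds to the carbene carbon and the branched CH(OTBS) carbon ends beside the CO-derived C1), and a single cyclization site, secured because the other ortho position carries the methoxy group that becomes C5–OMe while the MOM ether becomes C8–O. The trisubstituted alkene stands in a 1,5-relationship to the alkyne, so it could intercept the vinylcarbene only by forming a bicyclo[2.1.0] skeleton and should remain a spectator.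

Step 9
Reactants: 17 (S)-2-[1-(tert-butyldimethylsilyloxy)-4-methylpent-3-enyl]-4,5-dimethoxy-8-(methoxymethoxy)naphthalen-1-ol
Product: 18 (S)-2-[1-(tert-butyldimethylsilyloxy)-4-methylpent-3-enyl]-5-methoxy-8-(methoxymethoxy)naphthalene-1,4-dione
Conditions: (NH4)2Ce(NO3)6 (2.2 equiv), MeCN–H2O (4:1), 0 °C, 10 min; NaHCO3 work-up
Reagents that add atoms: water, O
Why: Oxidative demethylation of a para-methoxynaphthol by tetravalent cerium (two one-electron oxidations, capture of the C4 cation by water, loss of methanol) should occur in ring B first because only that ring has a free hydroxyl, after which the quinone carbonyls deactivate the dialkoxy ring A.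

Step 10
Reactants: 18 (S)-2-[1-(tert-butyldimethylsilyloxy)-4-methylpent-3-enyl]-5-methoxy-8-(methoxymethoxy)naphthalene-1,4-dione
Product: 19 (S)-8-hydroxy-2-(1-hydroxy-4-methylpent-3-enyl)-5-methoxynaphthalene-1,4-dione
Conditions: HCl (1 M in MeOH), MeOH–CH2Cl2, 0 °C → rt
Reagents that add atoms: none
Why: Acid-catalysed methanolysis should cleave both the aryl methoxymethyl acetal, helped by the peri carbonyl that hydrogen-bonds the released phenol, and the secondary silyl ether, while the electron-poor quinone disfavours ionization at C1' so that the S centre is not expected to racemize.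

Step 11
Reactants: 19 (S)-8-hydroxy-2-(1-hydroxy-4-methylpent-3-enyl)-5-methoxynaphthalene-1,4-dione; 20 3-methylbut-2-enoic acid
Product: 21 (S)-1-(8-hydroxy-5-methoxy-1,4-dioxo-1,4-dihydronaphthalen-2-yl)-4-methylpent-3-enyl 3-methylbut-2-enoate
Conditions: 20 (1.5 equiv), DCC (1.5 equiv), DMAP (0.1 equiv), CH2Cl2, 0 °C → rt, dark
Reagents that add atoms: none
Why: Steglich esterification should acylate only the secondary alcohol, because the C8 hydroxyl is held in a strong hydrogen bond to the C1 carbonyl as in other peri-hydroxy naphthoquinones, and catalytic DMAP at 0 °C limits migration of the enoate double bond.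

**Compound list**

1 | 4-methylpent-3-enoic acid | CC(C)=CCC(=O)O | starting material
2 | 1-(1H-imidazol-1-yl)-4-methylpent-3-en-1-one (acyl imidazolide) | CC(C)=CCC(=O)n1ccnc1 | intermediate
3 | N-methoxy-N,4-dimethylpent-3-enamide | CC(C)=CCC(=O)N(C)OC | intermediate
4 | ethynyltrimethylsilane | C#C[Si](C)(C)C | starting material
5 | lithium (trimethylsilyl)acetylide, LiC≡CSiMe3 | [Li]C#C[Si](C)(C)C | intermediate
6 | 6-methyl-1-(trimethylsilyl)hept-5-en-1-yn-3-one | CC(C)=CCC(=O)C#C[Si](C)(C)C | intermediate
7 | (S)-6-methyl-1-(trimethylsilyl)hept-5-en-1-yn-3-ol | C[Si](C)(C)C#C[C@H](CC=C(C)C)O | intermediate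
8 | (S)-tert-butyldimethyl{[6-methyl-1-(trimethylsilyl)hept-5-en-1-yn-3-yl]oxy}silane | C[Si](C)(C)C#C[C@H](CC=C(C)C)O[Si](C)(C)C(C)(C)C | intermediate
9 | (S)-tert-butyldimethyl[(6-methylhept-5-en-1-yn-3-yl)oxy]silane | C#C[C@H](CC=C(C)C)O[Si](C)(C)C(C)(C)C | intermediate
10 | 3-bromo-4-methoxyphenol | COc1ccc(O)cc1Br | starting material
11 | 2-bromo-1-methoxy-4-(methoxymethoxy)benzene | COCOc1ccc(OC)c(Br)c1 | intermediate
12 | chromium hexacarbonyl, Cr(CO)6 | O=C=[Cr](=C=O)(=C=O)(=C=O)(=C=O)=C=O | starting material
13 | [2-methoxy-5-(methoxymethoxy)phenyl]lithium | [Li]c1cc(OCOC)ccc1OC | intermediate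
14 | lithium pentacarbonyl[2-methoxy-5-(methoxymethoxy)benzoyl]chromate | [Li+].[O-]C(=[Cr](=C=O)(=C=O)(=C=O)(=C=O)=C=O)c1cc(OCOC)ccc1OC | intermediate
15 | pentacarbonyl{methoxy[2-methoxy-5-(methoxymethoxy)phenyl]methylidene}chromium | COC(=[Cr](=C=O)(=C=O)(=C=O)(=C=O)=C=O)c1cc(OCOC)ccc1OC | intermediate
16 | tricarbonyl{η6-(S)-2-[1-(tert-butyldimethylsilyloxy)-4-methylpent-3-enyl]-4,5-dimethoxy-8-(methoxymethoxy)naphthalen-1-ol}chromium, metal on ring B, written as two dot-joined parts | COc1ccc(OCOC)c2c(O)c([C@H](CC=C(C)C)O[Si](C)(C)C(C)(C)C)cc(OC)c12.O=C=[Cr](=C=O)=C=O | intermediate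
17 | (S)-2-[1-(tert-butyldimethylsilyloxy)-4-methylpent-3-enyl]-4,5-dimethoxy-8-(methoxymethoxy)naphthalen-1-ol | COc1ccc(OCOC)c2c(O)c([C@H](CC=C(C)C)O[Si](C)(C)C(C)(C)C)cc(OC)c12 | intermediate
18 | (S)-2-[1-(tert-butyldimethylsilyloxy)-4-methylpent-3-enyl]-5-methoxy-8-(methoxymethoxy)naphthalene-1,4-dione | COCOc1ccc(OC)c2c1C(=O)C([C@H](CC=C(C)C)O[Si](C)(C)C(C)(C)C)=CC2=O | intermediate
19 | (S)-8-hydroxy-2-(1-hydroxy-4-methylpent-3-enyl)-5-methoxynaphthalene-1,4-dione | COc1ccc(O)c2c1C(=O)C=C([C@H](CC=C(C)C)O)C2=O | intermediate
20 | 3-methylbut-2-enoic acid | CC(C)=CC(=O)O | starting material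
21 | (S)-1-(8-hydroxy-5-methoxy-1,4-dioxo-1,4-dihydronaphthalen-2-yl)-4-methylpent-3-enyl 3-methylbut-2-enoate | COc1ccc(O)c2c1C(=O)C=C([C@H](CC=C(C)C)OC(=O)C=C(C)C)C2=O | target

**Step count and risks**

Total step count: 11. Longest linear sequence: 9 steps (steps 1–5 and 8–11, from 4-methylpent-3-enoic acid).

Steps most likely to fail:

Step 8. The vinylcarbene and vinylketene intermediates can leak into indene or cyclobutenone formation or take up a second alkyne. The electron-rich naphthol, free or still bound to chromium, can also be lost during demetalation and chromatography, by aerial oxidation or by ionization of the benzylic silyloxy group beside the free hydroxyl. The fallback sets out from 15 and 9. The benzannulation is run in THF at 55 °C with Ac2O and Et3N present, so that the naphthol is acetylated as it forms. This should give the naphthyl acetate tricarbonylchromium complex F1, which air converts into (S)-2-[1-(tert-butyldimethylsilyloxy)-4-methylpent-3-enyl]-4,5-dimethoxy-8-(methoxymethoxy)naphthalen-1-yl acetate F2, a compound that can be chromatographed and stored. Just before the oxidation F2 is cleaved with K2CO3 in degassed MeOH under argon, which returns to the route at 17, taken into step 9 without isolation.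

Step 10. Under protic acid the freed C1' hydroxyl can add to the protonated trisubstituted alkene and close a tetrahydrofuran, methanol or chloride can add to the alkene or to C3 of the quinone, and the two protecting groups may leave at unequal rates. The fallback sets out from 18. The silyl ether alone is removed with HF·pyridine in THF–pyridine at 0 °C to give (S)-2-(1-hydroxy-4-methylpent-3-enyl)-5-methoxy-8-(methoxymethoxy)naphthalene-1,4-dione F3. F3 is esterified with 20 under the conditions of step 11 to (S)-1-[5-methoxy-8-(methoxymethoxy)-1,4-dioxo-1,4-dihydronaphthalen-2-yl]-4-methylpent-3-enyl 3-methylbut-2-enoate F4. With the C1' oxygen acylated the cyclization is no longer possible. The aryl acetal is then cleaved with Me2BBr in CH2Cl2 at −78 °C followed by aqueous NaHCO3, which returns to the route at 21.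

Step 3. The doubly activated methylene of 6 allows the skipped alkene to migrate into conjugation with the ynone under the basic ruthenium amide, which would consume the ketone or erode the enantioselectivity. The fallback sets out from 4. Lithiation and formylation with DMF (inverse quench into aqueous KH2PO4) give 3-(trimethylsilyl)prop-2-ynal F5. Brown allylation with (−)-Ipc2B(allyl) in Et2O at −78 °C, the reagent derived from (+)-α-pinene that by the chair transition-state model attacks the Si face of the aldehyde, should give (S)-1-(trimethylsilyl)hex-5-en-1-yn-3-ol F6. Cross-metathesis of F6 in 2-methylbut-2-ene with the second-generation Grubbs catalyst RuCl2(H2IMes)(PCy3)(=CHPh) turns the allyl group into the prenyl group and returns to the route at 7.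

**Further compounds**

F1 | step 8 | tricarbonyl{η6-(S)-2-[1-(tert-butyldimethylsilyloxy)-4-methylpent-3-enyl]-4,5-dimethoxy-8-(methoxymethoxy)naphthalen-1-yl acetate}chromium | COc1ccc(OCOC)c2c(OC(C)=O)c([C@H](CC=C(C)C)O[Si](C)(C)C(C)(C)C)cc(OC)c12.O=C=[Cr](=C=O)=C=O
F2 | step 8 | (S)-2-[1-(tert-butyldimethylsilyloxy)-4-methylpent-3-enyl]-4,5-dimethoxy-8-(methoxymethoxy)naphthalen-1-yl acetate | COc1ccc(OCOC)c2c(OC(C)=O)c([C@H](CC=C(C)C)O[Si](C)(C)C(C)(C)C)cc(OC)c12
F3 | step 10 | (S)-2-(1-hydroxy-4-methylpent-3-enyl)-5-methoxy-8-(methoxymethoxy)naphthalene-1,4-dione | COCOc1ccc(OC)c2c1C(=O)C([C@H](CC=C(C)C)O)=CC2=O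
F4 | step 10 | (S)-1-[5-methoxy-8-(methoxymethoxy)-1,4-dioxo-1,4-dihydronaphthalen-2-yl]-4-methylpent-3-enyl 3-methylbut-2-enoate | COCOc1ccc(OC)c2c1C(=O)C([C@H](CC=C(C)C)OC(=O)C=C(C)C)=CC2=O
F5 | step 3 | 3-(trimethylsilyl)prop-2-ynal | C[Si](C)(C)C#CC=O
F6 | step 3 | (S)-1-(trimethylsilyl)hex-5-en-1-yn-3-ol | C[Si](C)(C)C#C[C@H](CC=C)O
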